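**Retrosynthetic overview**
1. Locants (elemane numbering): ring C5–C10 with C10 = quaternary carbon (CH3 = C14, vinyl = C1=C2), C9 = CH2, C8 = acyloxy carbon, C7 = carbon bearing the acrylic acid (C11, C12 = CO2H, C13 = CH2), C6 = carbinol, C5 = carbon bearing C4(=C3H2)C15H2OH; β = ring face of the C10 methyl.
2. Late disconnections: the C8 ester (Z-acid from 3-methylfuran-2(5H)-one); the acrylic acid back to C7–CH2CH2OH (oxidation, α-methylenation, oxidation); the C8 carbinol back to a ketone.
3. Enabling feature: the oxygenated ring carbons C6 and C8 flank C7 next to the C9 methylene, the pattern of a 1,3-dioxygenated diene C9=C8–C7=C6; the cis vinyl (on C10) and 3-hydroxyprop-1-en-2-yl (on C5) groups are the doubly methylenated form of a lactol carbon (C1) and a ketone (C4) tied through the C15 oxygen into a 2H-pyran-3(6H)-one ring.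
4. Key disconnection: Diels–Alder union of diene 9 (7 carbons) with enantiopure pyranone 5 (8 carbons) forms C9–C10 (at the quaternary carbon) and C5–C6, giving the only carbocycle and the C10, C5 and C6 stereocentres, from which C7 and C8 are relayed.
5. Ring order: pyranone ring (step 2) and the purchased dihydrofuran ring first; cyclohexane ring in step 6; pyran ring opened in step 8 (vinyl + C15–OH), dihydrofuran ring opened in step 10 (C8 ketone + C12–OH).

Key step: step 6

Remark: 1, 6 and 20 are treated as catalogue chemicals.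
Remark: in step 3 the (S)-catalyst is assumed to give the (S)-ester; if the sense is opposite, the enantiomeric catalyst is used and nothing else changes.

**Step 1**
Reactants: 1 4-methylfuran-2-carbaldehyde
Product: 2 (4-methylfuran-2-yl)methanol
Conditions: NaBH4, MeOH, 0 °C
Reagents that add atoms: none
Why: Chemoselective borohydride reduction of the aldehyde, with no stereocentre formed.

**Step 2**
Reactants: 2 (4-methylfuran-2-yl)methanol
Product: 4 racemic pyranone lactol, via ring-opened ene-dione 3 (not isolated)
Conditions: N-bromosuccinimide (1.05 equiv), NaHCO3, NaOAc, THF/H2O 4:1, 0 °C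
Reagents that add atoms: water, O
Why: Achmatowicz rearrangement, in which bromonium-initiated oxidative opening of the furan gives the Z-ene-dione 3 and the primary hydroxyl recloses onto the aldehyde, so the only stereocentre (anomeric) is labile and forms racemic.

**Step 3**
Reactants: 4 racemic pyranone lactol
Product: 5 (S)-anomeric isobutyrate of the pyranone
Conditions: isobutyric anhydride (1.3 equiv), (S)-2-phenyl-2,3-dihydroimidazo[2,1-b][1,3]benzothiazole (benzotetramisole, 5 mol %), iPr2NEt (0.5 equiv), Na2SO4, CHCl3, 0 °C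
Reagents that add atoms: isobutyric anhydride, CC(C)C(=O)OC(=O)C(C)C
Why: Isothiourea-catalysed dynamic kinetic acylation of an Achmatowicz lactol, in which the anomers interconvert through ring-opened 3 faster than they are acylated and the chiral acyl-isothiouronium ion selects the anomer that gives the (S)-ester, so the catalyst sets the anomeric stereocentre.

**Step 4**
Reactants: 6 2-methyl-4,5-dihydrofuran
Product: 8 2-methyl-4,5-dihydrofuran-3-carbaldehyde, via vinylogous iminium chloride 7 (not isolated)
Conditions: POCl3 (1.1 equiv), DMF (3 equiv), CH2Cl2, 0 °C; then 6, 0 °C to rt; then aq. NaOAc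
Reagents that add atoms: N,N-dimethylformamide, CN(C)C=O; water, O
Why: Vilsmeier–Haack formylation at the nucleophilic β-carbon of the cyclic enol ether followed by hydrolysis of the iminium salt, with no stereocentre formed.

**Step 5**
Reactants: 8 2-methyl-4,5-dihydrofuran-3-carbaldehyde
Product: 9 exocyclic silyloxy diene (E)
Conditions: TBSOTf (1.15 equiv), Et3N (2 equiv), Et2O, −78 to 0 °C; filtration through basic alumina, used at once
Reagents that add atoms: tert-butyldimethylsilyl trifluoromethanesulfonate, CC(C)(C)[Si](C)(C)OS(=O)(=O)C(F)(F)F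
Why: Soft vinylogous enolisation (O-silylation of the vinylogous formate, then loss of a proton from the methyl group next to the ring oxocarbenium carbon) should give the s-cis-locked silyl dienol ether, the E geometry being favoured because the Z isomer would push the silyloxy group into the inside position of the diene.

**Step 6**
Reactants: 5 (S)-anomeric isobutyrate of the pyranone; 9 exocyclic silyloxy diene (1.5 equiv)
Product: 10 tricyclic Diels–Alder adduct
Conditions: toluene (2 M), 2,6-di-tert-butyl-4-methylphenol (1 mol %), 90 °C, sealed tube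
Reagents that add atoms: none
Why: Concerted but asynchronous normal-demand [4+2] cycloaddition in which the terminal CH2 of 9 (C9, the most nucleophilic diene carbon, pushed by both oxygens) bonds to the methyl-bearing β-carbon of the enone (C10) and the silyloxy-bearing terminus (C6) bonds to the α-carbon (C5). The closest known reaction type is the thermal Diels–Alder reaction of 6-alkoxy- and 6-acyloxy-2H-pyran-3(6H)-ones with oxygenated or s-cis-locked exocyclic dienes. The one new ring, the cyclohexene, is closed by intermolecular [4+2] cycloaddition, both σ-bonds forming suprafacially on each partner. C10 and C5 follow from suprafacial addition to the cyclic Z-enone (cis ring fusion, methyl and C5–H cis), with the absolute sense fixed by attack anti to the pseudoaxial anomeric isobutyrate next to C10, and C6 follows from endo placement of the ketone under the E-configured silyloxy terminus (OTBS cis to C4). The step needs regio-, endo and facial selectivity, secured by the matched donor/acceptor polarisation, by secondary overlap with the cyclic dienophile and by the anomeric stereocentre; the retarding β-methyl group should be offset by the locked s-cis geometry and double donor substitution of the diene.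

**Step 7**
Reactants: 10 tricyclic Diels–Alder adduct
Product: 11 C4-methylene adduct
Conditions: Cp2Ti(μ-CH2)(μ-Cl)AlMe2 (Tebbe reagent, 1.2 equiv), pyridine (0.2 equiv), THF/toluene, −40 to 0 °C; then 15% aq. NaOH
Reagents that add atoms: Tebbe reagent Cp2Ti(μ-CH2)(μ-Cl)AlMe2, C[Al-]1(C)C[Ti](C2C=CC=C2)(C2C=CC=C2)[Cl+]1
Why: Tebbe methylenation is non-basic and faster for ketones than for esters, so the C4 ketone should become the exocyclic methylene without epimerisation at C5, loss of the β-silyloxy group or attack on the anomeric ester and the enol ether.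

**Step 8**
Reactants: 11 C4-methylene adduct
Product: 14 bicyclic dienol, via lactol 12 (not isolated), via hydroxy aldehyde 13 (not isolated)
Conditions: Ph3PCH3Br (5 equiv), KN(SiMe3)2 (4.8 equiv), THF, 0 °C; then 11, 0 to 40 °C
Reagents that add atoms: methyltriphenylphosphonium bromide (as its ylide Ph3P=CH2), C[P+](c1ccccc1)(c1ccccc1)c1ccccc1.[Br-]
Why: Acyl transfer from the activated anomeric ester to the ylide (acylation of a phosphorus ylide by an ester) releases lactol 12, whose ring-opened neopentyl aldehyde 13 undergoes Wittig methylenation, so the pyran ring is unzipped to the C10 vinyl group and the free C15 alcohol with no stereocentre affected.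

**Step 9**
Reactants: 14 bicyclic dienol
Product: 15 C15 silyl ether
Conditions: TBSCl (1.3 equiv), imidazole (2.5 equiv), CH2Cl2, 0 °C to rt
Reagents that add atoms: tert-butyldimethylsilyl chloride, CC(C)(C)[Si](C)(C)Cl
Why: Standard silylation of the primary allylic alcohol.

**Step 10**
Reactants: 15 C15 silyl ether
Product: 17 hydroxy ketone, via cyclic hemiketal 16 (not isolated)
Conditions: pyridinium p-toluenesulfonate (0.2 equiv), acetone/H2O 10:1, 0 °C to rt
Reagents that add atoms: water, O
Why: Mild acid hydrolysis of the tetrasubstituted cyclic enol ether (protonation at C7, hydration to hemiketal 16, ring opening) should unmask the C8 ketone and the C12 alcohol while the poor leaving group OTBS stays on C6, and C7 is set under thermodynamic control with the side chain equatorial, trans to the 6-silyloxy group and free of a 1,3-diaxial clash with the axial C5 substituent.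

**Step 11**
Reactants: 17 hydroxy ketone
Product: 18 triethylsilyl ether ketone
Conditions: Et3SiCl (1.2 equiv), imidazole (2.5 equiv), CH2Cl2, −20 to 0 °C
Reagents that add atoms: chlorotriethylsilane, CC[Si](CC)(CC)Cl
Why: Selective silylation of the primary alcohol of the open-chain hydroxy ketone, which drains the ring–chain equilibrium because the tertiary hemiketal hydroxyl does not compete.

**Step 12**
Reactants: 18 triethylsilyl ether ketone
Product: 19 8β-alcohol
Conditions: LiBH(s-Bu)3 (L-Selectride, 1.5 equiv), THF, −78 °C; then H2O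
Reagents that add atoms: none
Why: Bulky-hydride reduction of a 2-substituted cyclohexanone, in which LiBH(s-Bu)3 attacks along the equatorial trajectory (the axial one is blocked by the syn-axial C10 methyl) and should deliver the axial 8β-alcohol cis to the equatorial C7 side chain.

**Step 13**
Reactants: 20 3-methylfuran-2(5H)-one
Product: 22 (Z)-4-acetoxy-2-methylbut-2-enoic acid, via sodium hydroxy-enoate 21 (not isolated)
Conditions: NaOH (1.05 equiv), H2O/THF, 0 °C to rt, evaporation; Ac2O (3 equiv), 4-(dimethylamino)pyridine (5 mol %), pyridine, 0 °C; then H2O, 0 °C, and 1 M HCl to pH 3, cold extraction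
Reagents that add atoms: sodium hydroxide, [Na+].[OH-]; acetic anhydride, CC(=O)OC(C)=O
Why: Saponification of the butenolide keeps the Z geometry fixed by the ring, and acetylation of the carboxylate salt before acidification prevents relactonisation.

**Step 14**
Reactants: 19 8β-alcohol; 22 (Z)-4-acetoxy-2-methylbut-2-enoic acid (2 equiv)
Product: 24 C8 ester, via mixed anhydride 23 (not isolated)
Conditions: 22, 2,4,6-trichlorobenzoyl chloride (2 equiv), Et3N (4 equiv), toluene, rt; then 19, 4-(dimethylamino)pyridine (2 equiv), toluene, rt to 50 °C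
Reagents that add atoms: none
Why: Yamaguchi esterification through mixed anhydride 23, the usual choice for angelate-type Z-acids because acyl transfer outruns Z to E isomerisation, should acylate the hindered axial alcohol with retention at C8.

**Step 15**
Reactants: 24 C8 ester
Product: 25 C12 aldehyde
Conditions: (COCl)2 (4 equiv), DMSO (8 equiv), CH2Cl2, −78 to −30 °C; then Et3N (12 equiv), −78 to 0 °C
Reagents that add atoms: none
Why: Under Swern conditions primary triethylsilyl ethers are converted directly into aldehydes, whereas TBS ethers, esters and alkenes are inert.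

**Step 16**
Reactants: 25 C12 aldehyde
Product: 27 α-methylene aldehyde, via Mannich base 26 (not isolated)
Conditions: dimethylmethylideneammonium iodide (Eschenmoser's salt, 4 equiv), Et3N (6 equiv), CH2Cl2, rt
Reagents that add atoms: dimethylmethylideneammonium iodide, C=[N+](C)C.[I-]
Why: Mannich reaction of the aldehyde enol with the preformed iminium salt and E1cB loss of dimethylamine (α-methylenation of an aldehyde) should install the C13 methylene without a secondary amine that could trigger vinylogous elimination of the C8 or C6 oxygen.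

**Step 17**
Reactants: 27 α-methylene aldehyde
Product: 28 bis-silylated acid
Conditions: NaClO2 (5 equiv), NaH2PO4 (5 equiv), 2-methyl-2-butene (30 equiv), t-BuOH/H2O 4:1, 0 °C to rt
Reagents that add atoms: sodium chlorite, [Na+].[O-]Cl=O
Why: Pinnick oxidation converts the 2-substituted acrolein into the acrylic acid without touching alkenes, esters or silyl ethers, with 2-methyl-2-butene scavenging hypochlorous acid.

**Step 18**
Reactants: 28 bis-silylated acid
Product: 29 target
Conditions: HF·pyridine, pyridine, THF, 0 °C to rt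
Reagents that add atoms: none
Why: Buffered, non-basic fluoride cleavage of both TBS ethers should leave the acetate, the Z-enoate and the acrylic acid intact, and the trans-1,3 relationship of the C6 hydroxyl and the C8 ester rules out acyl migration.

**Compound list**
1 | 4-methylfuran-2-carbaldehyde | O=Cc1cc(C)co1 | starting material
2 | (4-methylfuran-2-yl)methanol | OCc1cc(C)co1 | intermediate
3 | (2Z)-5-hydroxy-2-methyl-4-oxopent-2-enal | O=C/C(C)=C\C(=O)CO | intermediate
4 | 6-hydroxy-5-methyl-2H-pyran-3(6H)-one (racemic, anomers interconvert) | OC1OCC(=O)C=C1C | intermediate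
5 | (2S)-3-methyl-5-oxo-5,6-dihydro-2H-pyran-2-yl 2-methylpropanoate | CC(C)C(=O)O[C@@H]1OCC(=O)C=C1C | intermediate
6 | 2-methyl-4,5-dihydrofuran | CC1=CCCO1 | starting material
7 | N-methyl-N-[(2-methyl-4,5-dihydrofuran-3-yl)methylidene]methanaminium chloride | C[N+](C)=CC1=C(C)OCC1.[Cl-] | intermediate
8 | 2-methyl-4,5-dihydrofuran-3-carbaldehyde | CC1=C(C=O)CCO1 | intermediate
9 | tert-butyl(dimethyl){[(E)-(2-methylideneoxolan-3-ylidene)methyl]oxy}silane | C=C1OCC/C1=C\O[Si](C)(C)C(C)(C)C | intermediate
10 | tricyclic adduct: cyclohexene C5–C10 (C7=C8) fused at C7–C8 to a 2,3-dihydrofuran (O on C8, C11H2–C12H2 on C7) and cis-fused at C5–C10 to a tetrahydropyran-3-one [C10–C1H(OCOiPr)–O–C15H2–C4(=O)–C5]; 10β-CH3, 5β-H, 6α-OTBS, isobutyrate on the methyl face of the pyran ring | CC(C)C(=O)O[C@H]2[C@]1(C)CC3=C(CCO3)[C@H](O[Si](C)(C)C(C)(C)C)[C@@H]1C(=O)CO2 | intermediate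
11 | as 10 with C4=CH2 in place of the C4 ketone | CC(C)C(=O)O[C@H]2[C@]1(C)CC3=C(CCO3)[C@H](O[Si](C)(C)C(C)(C)C)[C@@H]1C(=C)CO2 | intermediate
12 | lactol of 11 (anomeric OH, both anomers) | OC2[C@]1(C)CC3=C(CCO3)[C@H](O[Si](C)(C)C(C)(C)C)[C@@H]1C(=C)CO2 | intermediate
13 | ring-opened form of 12: 10α-formyl, 10β-CH3, 6α-OTBS, 5α-(3-hydroxyprop-1-en-2-yl) on the dihydrofuran-fused cyclohexene | O=C[C@]1(C)CC2=C(CCO2)[C@H](O[Si](C)(C)C(C)(C)C)[C@@H]1C(=C)CO | intermediate
14 | dihydrofuran-fused cyclohexene (C7=C8, O on C8): 10α-vinyl, 10β-CH3, 6α-OTBS, 5α-(3-hydroxyprop-1-en-2-yl) | C=C[C@]1(C)CC2=C(CCO2)[C@H](O[Si](C)(C)C(C)(C)C)[C@@H]1C(=C)CO | intermediate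
15 | C15 tert-butyldimethylsilyl ether of 14 | C=C[C@]1(C)CC2=C(CCO2)[C@H](O[Si](C)(C)C(C)(C)C)[C@@H]1C(=C)CO[Si](C)(C)C(C)(C)C | intermediate
16 | cis-fused cyclic hemiketal of 17 (C8 bears OH and the ring O to C12; 7α-H) | C=C[C@]1(C)C[C@]2(O)[C@@H](CCO2)[C@H](O[Si](C)(C)C(C)(C)C)[C@@H]1C(=C)CO[Si](C)(C)C(C)(C)C | intermediate
17 | cyclohexanone (C8=O): 7β-(2-hydroxyethyl), 6α-OTBS, 5α-[3-(TBS-oxy)prop-1-en-2-yl], 10β-CH3, 10α-vinyl | C=C[C@]1(C)CC(=O)[C@@H](CCO)[C@H](O[Si](C)(C)C(C)(C)C)[C@@H]1C(=C)CO[Si](C)(C)C(C)(C)C | intermediate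
18 | C12 triethylsilyl ether of 17 | C=C[C@]1(C)CC(=O)[C@@H](CCO[Si](CC)(CC)CC)[C@H](O[Si](C)(C)C(C)(C)C)[C@@H]1C(=C)CO[Si](C)(C)C(C)(C)C | intermediate
19 | 8β-alcohol from 18 (8α-H, OH axial, cis to the 7β side chain and the 10β-methyl) | C=C[C@]1(C)C[C@@H](O)[C@@H](CCO[Si](CC)(CC)CC)[C@H](O[Si](C)(C)C(C)(C)C)[C@@H]1C(=C)CO[Si](C)(C)C(C)(C)C | intermediate
20 | 3-methylfuran-2(5H)-one | CC1=CCOC1=O | starting material
21 | sodium (2Z)-4-hydroxy-2-methylbut-2-enoate | [Na+].[O-]C(=O)/C(C)=C\CO | intermediate
22 | (2Z)-4-(acetyloxy)-2-methylbut-2-enoic acid | OC(=O)/C(C)=C\COC(C)=O | intermediate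
23 | (2Z)-4-(acetyloxy)-2-methylbut-2-enoic 2,4,6-trichlorobenzoic anhydride | O=C(OC(=O)c1c(Cl)cc(Cl)cc1Cl)/C(C)=C\COC(C)=O | intermediate
24 | 8β-[(2Z)-4-acetoxy-2-methylbut-2-enoyl] ester of 19 | C=C[C@]1(C)C[C@@H](OC(=O)/C(C)=C\COC(C)=O)[C@@H](CCO[Si](CC)(CC)CC)[C@H](O[Si](C)(C)C(C)(C)C)[C@@H]1C(=C)CO[Si](C)(C)C(C)(C)C | intermediate
25 | C12 aldehyde from 24 (7β-CH2CHO) | C=C[C@]1(C)C[C@@H](OC(=O)/C(C)=C\COC(C)=O)[C@@H](CC=O)[C@H](O[Si](C)(C)C(C)(C)C)[C@@H]1C(=C)CO[Si](C)(C)C(C)(C)C | intermediate
26 | Mannich base of 25: 7β-CH(CH2NMe2)CHO, both C11 epimers | C=C[C@]1(C)C[C@@H](OC(=O)/C(C)=C\COC(C)=O)[C@@H](C(CN(C)C)C=O)[C@H](O[Si](C)(C)C(C)(C)C)[C@@H]1C(=C)CO[Si](C)(C)C(C)(C)C | intermediate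
27 | α-methylene aldehyde: 7β-(3-oxoprop-1-en-2-yl) | C=C[C@]1(C)C[C@@H](OC(=O)/C(C)=C\COC(C)=O)[C@@H](C(=C)C=O)[C@H](O[Si](C)(C)C(C)(C)C)[C@@H]1C(=C)CO[Si](C)(C)C(C)(C)C | intermediate
28 | 6,15-bis(tert-butyldimethylsilyl) ether of the target acid | C=C[C@]1(C)C[C@@H](OC(=O)/C(C)=C\COC(C)=O)[C@@H](C(=C)C(=O)O)[C@H](O[Si](C)(C)C(C)(C)C)[C@@H]1C(=C)CO[Si](C)(C)C(C)(C)C | intermediate
29 | 2-[(1S,2R,3S,4S,6R)-6-{[(2Z)-4-(acetyloxy)-2-methylbut-2-enoyl]oxy}-4-ethenyl-2-hydroxy-3-(3-hydroxyprop-1-en-2-yl)-4-methylcyclohexyl]prop-2-enoic acid | C=C[C@]1(C)C[C@@H](OC(=O)/C(C)=C\COC(C)=O)[C@@H](C(=C)C(=O)O)[C@H](O)[C@@H]1C(=C)CO | target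

Total step count: 18. Longest linear sequence: 15 steps (1–3, 6–12, 14–18).

**Steps most likely to fail**

Step 6. The cycloaddition may be too slow at the β,β-disubstituted enone carbon, so that diene dimerisation or decomposition, or hetero-Diels–Alder addition of the enone to the exocyclic enol ether, takes over; endo and facial control may also erode at the temperature needed. The fallback sets out from 5 and returns at 10. Bromination and dehydrobromination of 5 (Br2, CH2Cl2, −20 °C; then Et3N, 0 °C) should give (S)-4-bromo-6-isobutyryloxy-5-methyl-2H-pyran-3(6H)-one F1, an α-halo enone and a much stronger dienophile. Cycloaddition with 9 (toluene, 50 °C) should give, with the same regio-, endo and facial sense, the C5-bromo adduct F2. Zn dust with NH4Cl in MeOH/THF at 0 °C then removes the bromine through the zinc enolate, which is expected to protonate on the face away from the neighbouring silyloxy group and so return the cis-fused ketone 10.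

Step 3. The methyl group next to the anomeric carbon may lower the enantiodiscrimination of the dynamic kinetic acylation, or the amine base may eject the acyloxy group (oxidopyrylium formation). The fallback sets out from 4 and returns at 14. Racemic 4 is esterified with (S)-2-methoxy-2-phenylacetic acid (N,N'-dicyclohexylcarbodiimide, 4-(dimethylamino)pyridine, CH2Cl2, 0 °C). The two anomeric esters are diastereomers and are separated by chromatography or crystallisation; the one wanted is (2S)-3-methyl-5-oxo-5,6-dihydro-2H-pyran-2-yl (2S)-2-methoxy-2-phenylacetate F3, and the other is saponified back to 4 and recycled. F3 replaces 5 in the conditions of step 6 to give the auxiliary-bearing adduct F4, the conditions of step 7 give the auxiliary-bearing C4-methylene compound F5, and the ylide of step 8 strips the auxiliary by the same acyl transfer to give 14.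

Step 14. Acylation of the hindered axial alcohol may be sluggish, and the activated angelate-type acyl donor may isomerise from Z to E before transfer. The fallback sets out from 19 and returns at 24. 19 is acylated with the small, geometrically indifferent 2-[bis(2,2,2-trifluoroethoxy)phosphoryl]propanoic acid (N,N'-dicyclohexylcarbodiimide, 4-(dimethylamino)pyridine, CH2Cl2) to give the 8β-phosphonopropanoate F6. A Still–Gennari olefination (KN(SiMe3)2, 18-crown-6, THF, −78 °C; then 2-oxoethyl acetate) then builds the Z-trisubstituted enoate on the ester and should give 24.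

**Further compounds**
F1 | step 6 | (2S)-4-bromo-3-methyl-5-oxo-5,6-dihydro-2H-pyran-2-yl 2-methylpropanoate | CC(C)C(=O)O[C@@H]1OCC(=O)C(Br)=C1C
F2 | step 6 | C5-bromo analogue of adduct 10 (Br in place of 5β-H) | CC(C)C(=O)O[C@H]2[C@]1(C)CC3=C(CCO3)[C@H](O[Si](C)(C)C(C)(C)C)[C@]1(Br)C(=O)CO2
F3 | step 3 | (2S)-3-methyl-5-oxo-5,6-dihydro-2H-pyran-2-yl (2S)-2-methoxy-2-phenylacetate | CO[C@H](C(=O)O[C@@H]1OCC(=O)C=C1C)c1ccccc1
F4 | step 3 | analogue of adduct 10 with the (S)-2-methoxy-2-phenylacetate as anomeric ester | CO[C@H](C(=O)O[C@H]2[C@]1(C)CC3=C(CCO3)[C@H](O[Si](C)(C)C(C)(C)C)[C@@H]1C(=O)CO2)c1ccccc1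
F5 | step 3 | analogue of 11 with the (S)-2-methoxy-2-phenylacetate as anomeric ester | CO[C@H](C(=O)O[C@H]2[C@]1(C)CC3=C(CCO3)[C@H](O[Si](C)(C)C(C)(C)C)[C@@H]1C(=C)CO2)c1ccccc1
F6 | step 14 | 8β-{2-[bis(2,2,2-trifluoroethoxy)phosphoryl]propanoyl} ester of 19 (both epimers at the phosphonate carbon) | C=C[C@]1(C)C[C@@H](OC(=O)C(C)P(=O)(OCC(F)(F)F)OCC(F)(F)F)[C@@H](CCO[Si](CC)(CC)CC)[C@H](O[Si](C)(C)C(C)(C)C)[C@@H]1C(=C)CO[Si](C)(C)C(C)(C)C
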